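## The problem

- **Numbering.** The decalin carbons are C1 (CH carrying the carboxyl), C2 (CHMe), C3, C4, C4a (quaternary, Me), C5 (alkene carbon carrying the 4-methylpent-3-enyl chain), C6, C7, C8 and C8a (quaternary, Me). Ring A is C1–C4 with C4a and C8a, ring B is C4a, C5–C8 and C8a. β is the face of the two angular methyl groups, α the opposite face.
- **Ring fusion.** Target 24 is a cis-fused octalin whose fusion carbons C4a and C8a are adjacent, both quaternary and both methyl-bearing, so the central task is to make this congested pair with control of absolute configuration.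
- **Ring A stereocentres.** C1 carries the carboxyl β and C2 the methyl α. C1 is α to a carbonyl, and its target configuration is the stable one: C1 and C2 substituents are both equatorial in the chair with axial C8a–Me, whereas the C1 epimer has a syn-pentane contact in either chair. C1 can therefore be corrected by equilibration. C2 cannot be epimerised and must be set kinetically under the influence of the ring fusion and C1.
- **Ring B.** It needs a C5=C6 alkene with the chain on C5 and nothing at C8. Because C4a has no hydrogen, a C5 carbonyl can only enolise towards C6, which fixes the alkene position.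
- **Glycerol centre.** It is too remote to exchange stereochemical information with the decalin, so the decalin must be made as a single enantiomer on its own and the glycerol unit taken from the chiral pool.
- **Sensitive groups.** The two trisubstituted alkenes do not survive hydrogenation, hypochlorite or cation-forming acid. The 1,3-diacylglycerol with a free secondary hydroxyl is prone to acyl migration. The C1 carboxyl is too hindered for easy acyl substitution.
- **Enabling feature.** C4a and C8a with their cis methyls are the tetrasubstituted alkene of a 2,3-dimethylcyclohex-2-ene-1,4-dione, whose C5 and C8 carbonyls activate it as a dienophile. C1–C4, with carbon substituents on C1 and C2, are a 1,2-disubstituted butadiene.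

## Retrosynthesis

**Glyceride last.** The acetate C–O bond of 24 is cut to diol 23, and the diol is masked as acetonide 22. Acyl migration is the main hazard of the glyceride, so it is built at the very end under weakly acidic and weakly basic conditions. The forward steps need only primary-selective acetylation.

**C5–side-chain bond.** In 22 the sp2–sp3 bond between C5 and the chain is cut to enol triflate 19 and alkylzinc 21 (from bromide 20). The neighbouring option, Grignard addition to a C5 ketone and dehydration, leaves endo/exo ambiguity and risks cationic shifts next to two quaternary carbons. The triflate route fixes C5=C6 and brings both trisubstituted alkenes in only after all reductions and oxidations are done. The forward reaction needs a cross-coupling that tolerates an ester and an acetonide.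

**Ester alkyl–oxygen bond.** Triflate 19 comes from keto ester 18, which is cut at the O–CH2 bond to keto acid 16 and (R)-solketal 17. Cutting the alkyl–oxygen bond (Mitsunobu) rather than the acyl–oxygen bond avoids attack at the hindered C1 carbonyl.

**C1 oxidation level and configuration.** Acid 16 goes back to β-aldehyde 15, its α-epimer 14 and diol 13. The aldehyde is the one oxidation level at which C1 epimerises easily, and the target configuration is the thermodynamic one.

**C8 oxygen and the distinction between C5 and C8.** Diol 13 comes from dihydroxy ketone 11 by deoxygenation at C8, and 11 from enol ether 9, which comes from dione 7. The two carbonyls of 7 are nearly alike sterically, so the distinction is made structurally. The C1–CH2OH is cis to C8 and can close a five-ring enol ether onto C8, while the same closure onto C5 would need a bridgehead C5=C6 bond. With C8 masked, C5 is parked as an alcohol, and the C8 carbonyl is removed while the molecule has no alkene.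

**C2–H and C3–H.** Dione 7 comes from octalin 6 by hydrogenation from the β face, anti to the C1 substituent.

**Key cut, C8a–C1 and C4a–C4.** Adduct 6 is cut to ene-dione 2 and diene 5. This is the only cut that makes both quaternary carbons, ring A and the carboxyl carbon at once from two small fragments of similar size. The forward reaction needs a [4+2] addition to a tetrasubstituted alkene with endo and enantiofacial control.

**Fragments.** Ene-dione 2 comes from enone 1 by γ-oxidation. Diene 5 comes from enynol 3 through silyl ether 4 by semihydrogenation.

## Roads not taken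

**Alternative 1: intramolecular Diels–Alder.**
- Cut: C4a–C8a and C7–C8.
- Forward step: trienone A1 is an isopropenyl ketone (C8=C8a–C1=O) tethered through C2–C4 to the (Z)-diene C4a=C5–C6=C7, with the chain already on C5. Activated at C1=O by MeAlCl2, it would close rings A and B together to octalone A2.
- Merits: both rings, both quaternary carbons, the C5=C6 alkene and the side chain arrive in one step. The (Z)-diene enforces cis fusion. No C8 oxygen has to be removed.
- Weak points: the new bond joins a fully substituted diene terminus to a 1,1-disubstituted dienophile carbon. A1 needs a geometrically pure tetrasubstituted alkene and an enolisable C2 stereocentre that must survive a strong Lewis acid, which also threatens the isopropenyl ketone and the prenyl-type alkene. A2 has a ketone at C1, so a one-carbon homologation at a carbonyl flanked by a quaternary and a tertiary carbon is still required, with C1 to be set afterwards.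
- Comparison: in ring construction and in having nothing to deoxygenate this road is more economical than the chosen plan. The chosen plan sets against it fragments reachable in one to three steps, no stereodefined tetrasubstituted diene, and the carboxyl carbon already attached to C1 after the key step.

**Alternative 2: dihydropyran Claisen.**
- Cut: C4a–C8a only.
- Forward step: heating dihydropyran A3 (about 200 °C, base-washed glass) would rearrange the allyl vinyl ether C8a=C1–O–C6–C5=C4a through a boat transition state. This contracts the oxacycle to ring B and gives cyclohexenyl ethyl ketone A4.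
- Merits: the quaternary–quaternary bond forms intramolecularly with chirality transfer from one C–O stereocentre (C6) and the alkene geometry, without asymmetric catalysis at the hindered bond. Ring B emerges with C5=C6 and the chain in place and no C8 oxygen.
- Weak points: A3 must be made enantioenriched with a stereodefined tetrasubstituted alkene. The temperature is high. Ring A is still open (C2–C3 to be closed by enolate alkylation, setting C2). C1 is again a ketone that must be homologated.
- Comparison: for the absolute configuration of C4a and C8a this road is better founded than the chosen one. The chosen plan sets against it that ring A and the carboxyl carbon arrive in the same step as the quaternary carbons, that the route is much shorter, and that a racemic cycloaddition with separation is available as a fallback for enantiocontrol.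

**Alternative 3: ring-contracting Ireland–Claisen.**
- Cut: C1–C8a.
- Forward step: the silyl ketene acetal of ten-membered lactone A5 (LiN(SiMe3)2, Me3SiCl) would rearrange through O–C7–C8=C8a. This forms C1–C8a, closes ring A and releases the carboxyl, giving octalin acid A6.
- Merits: C1 is delivered at the carboxyl oxidation level. The tether guarantees cis fusion and transfers chirality from C7 to C8a. Ring B carries oxygen only at C5, so there is no C5/C8 distinction to make and no deoxygenation at C8.
- Weak points: ring B with the C4a quaternary centre and the C5 and C7 carbinol centres must first be made enantioselectively. A ten-membered lactone has to be closed onto a hindered allylic alcohol. The carboxyl comes out cis to C8 and must be epimerised at the acid or ester level, where that is hard. C7=C8 must be reduced and C5–OTBS converted to ketone, triflate and chain.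
- Comparison: this road is better in oxidation-state economy at C1 and in ring-B simplicity. The chosen plan sets against it a convergent first stage from purchasable fragments, no medium-ring lactonisation, and C1 epimerisation at the aldehyde level.

Key step: step 4

Assumptions (remarks on the chemistry):
- The enantiomer of the prolinol-derived oxazaborolidinium is taken to be the one that gives 6 in the configuration drawn.
- The C5 carbinol configuration in 10–13 is left open, because C5 is re-oxidised in step 9.
- (R)-Solketal gives the (S)-glyceryl centre of 24 without any change at the stereocentre; only the CIP priorities change.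

## Route

Step 1
Reactants: 1 2,3-dimethylcyclohex-2-en-1-one
Product: 2 2,3-dimethylcyclohex-2-ene-1,4-dione
Conditions: Rh2(cap)4 (dirhodium tetrakis(caprolactamate), 1 mol %), t-BuOOH (70% aq), 1,2-dichloroethane, 40 °C
Reagents that add atoms: tert-butyl hydroperoxide, CC(C)(C)OO
Why: Allylic γ-oxidation of an enone to the ene-dione; tert-butylperoxyl radical abstracts hydrogen from the ring CH2 (secondary allylic, favoured over the methyl C–H), and the base-free medium limits tautomerisation to the hydroquinone.

Step 2
Reactants: 3 (E)-3-methylpent-2-en-4-yn-1-ol
Product: 4 tert-butyldimethylsilyl ether of 3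
Conditions: TBSCl, imidazole, CH2Cl2, 0 °C → rt
Reagents that add atoms: tert-butyldimethylsilyl chloride, CC(C)(C)[Si](C)(C)Cl
Why: Standard silylation of a primary allylic alcohol; it makes the later diene less volatile and acid-tolerant.

Step 3
Reactants: 4 tert-butyldimethylsilyl ether of 3
Product: 5 (E)-tert-butyldimethyl[(3-methylpenta-2,4-dien-1-yl)oxy]silane
Conditions: H2 (1 atm), Pd/CaCO3 poisoned with Pb(OAc)2 (Lindlar catalyst), quinoline, hexane, rt
Reagents that add atoms: none
Why: Semihydrogenation of the terminal alkyne; the poisoned palladium reduces the alkyne much faster than the resulting diene, and the (E)-trisubstituted alkene is untouched.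

Step 4
Reactants: 2 2,3-dimethylcyclohex-2-ene-1,4-dione; 5 (E)-tert-butyldimethyl[(3-methylpenta-2,4-dien-1-yl)oxy]silane
Product: 6 endo adduct, (1R,4aS,8aR)-1-{[(tert-butyldimethylsilyl)oxy]methyl}-2,4a,8a-trimethyl-1,4,4a,6,7,8a-hexahydronaphthalene-5,8-dione (cis-fused; C1–CH2OTBS α, angular methyls β, C2=C3)
Conditions: 3,3-diphenyl-1-(o-tolyl)tetrahydro-1H,3H-pyrrolo[1,2-c][1,3,2]oxazaborole·AlBr3 (20 mol %, one enantiomer, whichever gives 6), 5 (2 equiv), CH2Cl2, −78 → −20 °C
Reagents that add atoms: none
Why: Proposed new method: the chiral oxazaborolidinium Lewis acid binds one carbonyl oxygen of 2 (the future C8=O), lowers the LUMO of the tetrasubstituted alkene and makes its β-carbon (future C4a) the more electrophilic, so that the unsubstituted CH2 terminus of 5 bonds there first in a concerted, asynchronous [4+2] addition; the closest known reactions are thermal, high-pressure and Lewis-acid Diels–Alder additions to the methyl-bearing double bond of 2,3-dimethylquinones and cyclohex-2-ene-1,4-diones, and oxazaborolidinium-catalysed quinone Diels–Alder reactions, none of which combines asymmetric catalysis with a fully substituted ene-dione. Ring A is closed in this single step by cycloaddition, C4a–C4 and C8a–C1 forming suprafacially on both partners. The cis relation of C4a and C8a follows from suprafacial addition to a cyclic alkene. Their absolute configuration is set by the catalyst, which must choose between the two mirror-image pairings of diene terminus and alkene carbon through its binding site and the face it shields. C1 is set by the (E) geometry of 5 and the endo orientation (ring B carbonyls under the diene, methyls outside), which places CH2OTBS α. The step needs endo selectivity (step 6 requires C1–CH2O cis to C8), enantioselectivity, and no tautomerisation of 2 to 2,3-dimethylhydroquinone. Endo preference is secured by the methyl groups clashing with the diene backbone in the exo mode; the aprotic Lewis acid, low temperature and excess diene guard against tautomerisation. Because 2 is C2-symmetric there is no regiochemical issue beyond the enantio-determining pairing.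

Step 5
Reactants: 6 endo adduct
Product: 7 (1R,2R,4aS,8aR)-1-{[(tert-butyldimethylsilyl)oxy]methyl}-2,4a,8a-trimethyloctahydronaphthalene-5,8-dione (C1–CH2OTBS α, C2–Me α, angular methyls β)
Conditions: H2 (1–3 atm), 10% Pd/C, EtOAc, rt
Reagents that add atoms: none
Why: Heterogeneous syn-hydrogenation of the trisubstituted C2=C3 alkene; hydrogen is delivered to the convex β face, anti to the allylic C1–CH2OTBS group and to ring B folded under ring A, which puts the C2 methyl α; the α-quaternary ketones are not reduced.

Step 6
Reactants: 7 silyl ether dione
Product: 9 tricyclic enol ether ketone (C1–CH2–O–C8 bridge on the α face; C7=C8 enol ether; C5 ketone), via hydroxy dione 8 (not isolated)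
Conditions: TBAF, THF, 0 °C → rt; then PPTS (10 mol %), toluene, reflux, Dean–Stark trap
Reagents that add atoms: none
Why: Fluoride desilylation frees the C1–CH2OH, which is cis to C8, and acid-catalysed cyclodehydration of this γ-hydroxy ketone gives the five-ring enol ether. Only C8 can respond, because closure onto C5 would need a bridgehead C5=C6 bond (Bredt strain), and any C5 hemiketal, unable to lose water, drains back through 8 as water is removed.

Step 7
Reactants: 9 tricyclic enol ether ketone
Product: 11 dihydroxy ketone (C1–CH2OH α, C5–OH, C8 ketone), via hydroxy enol ether 10 (not isolated)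
Conditions: NaBH4, MeOH, 0 °C; then 1 M HCl, THF, rt
Reagents that add atoms: water, O
Why: Borohydride reduces the only ketone (C5); aqueous acid then hydrolyses the enol ether (protonation at C7, hydration of the oxocarbenium ion), releasing the C8 ketone and the C1–CH2OH. The C5 configuration is irrelevant.

Step 8
Reactants: 11 dihydroxy ketone
Product: 13 diol (C1–CH2OH α, C2–Me α, C5–OH, C8 methylene), via C8 hydrazone 12 (not isolated)
Conditions: N2H4·H2O, KOH, diethylene glycol, 130 °C, then 200 °C
Reagents that add atoms: hydrazine hydrate, NN.O (its nitrogen atoms remain only in intermediate 12)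
Why: Wolff–Kishner reduction (Huang-Minlon procedure): hydrazone formation at C8, then base-induced loss of N2. At this stage the substrate has no alkene, ester or epimerisable centre, and both hydroxyl groups are inert.

Step 9
Reactants: 13 diol
Product: 15 β-aldehyde ketone (C1–CHO β, trans to C2–Me; C5 ketone), via cis keto aldehyde 14 (not isolated)
Conditions: (COCl)2, DMSO, CH2Cl2, −78 °C; Et3N, −78 → 0 °C; then DBU, CH2Cl2, rt
Reagents that add atoms: none
Why: Swern oxidation converts both alcohols at once (both alkoxysulfonium ions exist before base is added, so no lactol can be over-oxidised to a lactone). DBU then epimerises C1 through the enol to the β-aldehyde, the thermodynamic isomer with C1 and C2 substituents both equatorial.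

Step 10
Reactants: 15 β-aldehyde ketone
Product: 16 keto acid, (1S,2R,4aS,8aR)-2,4a,8a-trimethyl-5-oxodecahydronaphthalene-1-carboxylic acid
Conditions: NaClO2, NaH2PO4, 2-methyl-2-butene, t-BuOH/H2O, 0 °C → rt
Reagents that add atoms: sodium chlorite, [Na+].[O-]Cl=O
Why: Pinnick oxidation of the hindered aldehyde under buffered conditions, which leave the ketone and the C1 configuration untouched.

Step 11
Reactants: 16 keto acid; 17 (R)-solketal
Product: 18 [(4S)-2,2-dimethyl-1,3-dioxolan-4-yl]methyl ester of 16
Conditions: PPh3, DIAD, THF, 0 °C → rt
Reagents that add atoms: none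
Why: Mitsunobu esterification: the carboxylate attacks the primary alkoxyphosphonium carbon of 17, so the hindered acyl carbon is never attacked and neither C1 nor the dioxolane stereocentre is touched.

Step 12
Reactants: 18 keto ester
Product: 19 C5 enol triflate of 18 (C5=C6)
Conditions: KN(SiMe3)2, THF, −78 °C; PhNTf2, −78 → 0 °C
Reagents that add atoms: N-phenylbis(trifluoromethanesulfonimide), O=S(=O)(N(c1ccccc1)S(=O)(=O)C(F)(F)F)C(F)(F)F
Why: Kinetic enolisation at C6, the only enolisable position of the C5 ketone because C4a is quaternary, followed by O-triflation. The ketone α-CH2 is far more acidic and accessible than the tertiary C1–H of the ester.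

Step 13
Reactants: 19 enol triflate; 20 5-bromo-2-methylpent-2-ene
Product: 22 [(4S)-2,2-dimethyl-1,3-dioxolan-4-yl]methyl (1S,2R,4aR,8aR)-2,4a,8a-trimethyl-5-(4-methylpent-3-en-1-yl)-1,2,3,4,4a,7,8,8a-octahydronaphthalene-1-carboxylate, via homoprenylzinc bromide 21 (not isolated)
Conditions: 20, Zn dust, LiCl, THF, 50 °C; then 19, Pd(dppf)Cl2 (5 mol %), THF, 60 °C
Reagents that add atoms: zinc, [Zn] (held only in intermediate 21)
Why: Zinc insertion into the primary bromide, then Negishi coupling with the alkenyl triflate. The bidentate ferrocenylphosphine suppresses β-hydride elimination, the organozinc tolerates ester and acetonide, and the alkene position is fixed by the triflate.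

Step 14
Reactants: 22 acetonide ester
Product: 23 (2S)-2,3-dihydroxypropyl ester (1-monoacylglycerol)
Conditions: AcOH/H2O (4:1), 40 °C
Reagents that add atoms: none
Why: Acid-catalysed acetonide hydrolysis; acetic acid is too weak to protonate the trisubstituted alkenes, and the hindered acyl group does not migrate.

Step 15
Reactants: 23 diol ester
Product: 24 (2S)-3-acetoxy-2-hydroxypropyl (1S,2R,4aR,8aR)-2,4a,8a-trimethyl-5-(4-methylpent-3-en-1-yl)-1,2,3,4,4a,7,8,8a-octahydronaphthalene-1-carboxylate (target)
Conditions: AcCl (1.05 equiv), 2,4,6-collidine, CH2Cl2, −78 °C
Reagents that add atoms: acetyl chloride, CC(=O)Cl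
Why: Kinetically selective acylation of the primary hydroxyl of a 1,2-diol; the hindered weak base and low temperature suppress acetyl migration to the secondary oxygen.

## Compound list

1 | 2,3-dimethylcyclohex-2-en-1-one | CC1=C(C)C(=O)CCC1 | starting material
2 | 2,3-dimethylcyclohex-2-ene-1,4-dione | CC1=C(C)C(=O)CCC1=O | intermediate
3 | (E)-3-methylpent-2-en-4-yn-1-ol | C#C/C(C)=C/CO | starting material
4 | (E)-tert-butyldimethyl[(3-methylpent-2-en-4-yn-1-yl)oxy]silane | C#C/C(C)=C/CO[Si](C)(C)C(C)(C)C | intermediate
5 | (E)-tert-butyldimethyl[(3-methylpenta-2,4-dien-1-yl)oxy]silane | C=C/C(C)=C/CO[Si](C)(C)C(C)(C)C | intermediate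
6 | endo adduct, (1R,4aS,8aR)-1-(TBSO-methyl)-2,4a,8a-trimethyl-1,4,4a,6,7,8a-hexahydronaphthalene-5,8-dione | CC(C)(C)[Si](C)(C)OC[C@@H]1C(C)=CC[C@]2(C)C(=O)CCC(=O)[C@]12C | intermediate
7 | (1R,2R,4aS,8aR)-1-(TBSO-methyl)-2,4a,8a-trimethyloctahydronaphthalene-5,8-dione | CC(C)(C)[Si](C)(C)OC[C@@H]1[C@H](C)CC[C@]2(C)C(=O)CCC(=O)[C@]12C | intermediate
8 | hydroxy dione (desilylated 7, C1–CH2OH α; in equilibrium with its hemiketals) | OC[C@@H]1[C@H](C)CC[C@]2(C)C(=O)CCC(=O)[C@]12C | intermediate (not isolated)
9 | tricyclic enol ether ketone (C1–CH2–O–C8, C7=C8, C5 ketone) | C[C@@H]1CC[C@]2(C)C(=O)CC=C3OC[C@H]1[C@]23C | intermediate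
10 | hydroxy enol ether (C5 alcohol of 9, C5 configuration open) | C[C@@H]1CC[C@]2(C)C(O)CC=C3OC[C@H]1[C@]23C | intermediate (not isolated)
11 | dihydroxy ketone (C1–CH2OH α, C5–OH, C8 ketone) | OC[C@@H]1[C@H](C)CC[C@]2(C)C(O)CCC(=O)[C@]12C | intermediate
12 | C8 hydrazone of 11 | OC[C@@H]1[C@H](C)CC[C@]2(C)C(O)CC/C(=N\N)[C@]12C | intermediate (not isolated)
13 | diol (C1–CH2OH α, C2–Me α, C5–OH, C8 methylene) | OC[C@@H]1[C@H](C)CC[C@]2(C)C(O)CCC[C@]12C | intermediate
14 | cis keto aldehyde (C1–CHO α, C5 ketone) | O=C[C@@H]1[C@H](C)CC[C@]2(C)C(=O)CCC[C@]12C | intermediate (not isolated)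
15 | β-aldehyde ketone (C1–CHO β, trans to C2–Me, C5 ketone) | O=C[C@H]1[C@H](C)CC[C@]2(C)C(=O)CCC[C@]12C | intermediate
16 | (1S,2R,4aS,8aR)-2,4a,8a-trimethyl-5-oxodecahydronaphthalene-1-carboxylic acid | OC(=O)[C@H]1[C@H](C)CC[C@]2(C)C(=O)CCC[C@]12C | intermediate
17 | (R)-solketal, (R)-(2,2-dimethyl-1,3-dioxolan-4-yl)methanol | OC[C@@H]1COC(C)(C)O1 | starting material
18 | [(4S)-2,2-dimethyl-1,3-dioxolan-4-yl]methyl ester of 16 | O=C(OC[C@@H]3COC(C)(C)O3)[C@H]1[C@H](C)CC[C@]2(C)C(=O)CCC[C@]12C | intermediate
19 | C5 enol triflate of 18 (C5=C6) | O=C(OC[C@@H]3COC(C)(C)O3)[C@H]1[C@H](C)CC[C@]2(C)C(OS(=O)(=O)C(F)(F)F)=CCC[C@]12C | intermediate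
20 | 5-bromo-2-methylpent-2-ene | CC(C)=CCCBr | starting material
21 | (4-methylpent-3-en-1-yl)zinc bromide | CC(C)=CCC[Zn]Br | intermediate (not isolated)
22 | [(4S)-2,2-dimethyl-1,3-dioxolan-4-yl]methyl (1S,2R,4aR,8aR)-2,4a,8a-trimethyl-5-(4-methylpent-3-en-1-yl)-1,2,3,4,4a,7,8,8a-octahydronaphthalene-1-carboxylate | O=C(OC[C@@H]3COC(C)(C)O3)[C@H]1[C@H](C)CC[C@]2(C)C(CCC=C(C)C)=CCC[C@]12C | intermediate
23 | (2S)-2,3-dihydroxypropyl ester of the same acid | O=C(OC[C@@H](O)CO)[C@H]1[C@H](C)CC[C@]2(C)C(CCC=C(C)C)=CCC[C@]12C | intermediate
24 | (2S)-3-acetoxy-2-hydroxypropyl (1S,2R,4aR,8aR)-2,4a,8a-trimethyl-5-(4-methylpent-3-en-1-yl)-1,2,3,4,4a,7,8,8a-octahydronaphthalene-1-carboxylate | CC(=O)OC[C@H](O)COC(=O)[C@H]1[C@H](C)CC[C@]2(C)C(CCC=C(C)C)=CCC[C@]12C | target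

## Step count and least certain steps

Total: 15 steps. Longest linear sequence: 14 steps (3 → 24, steps 2–15).

**Step 4 (key step, proposed new method).**
- What may go wrong: Lewis-acid-promoted tautomerisation of 2 to the hydroquinone may outrun a slow addition to a tetrasubstituted alkene. The two mirror-image pairings may be poorly distinguished, because the dienophile has no α-vinyl hydrogen to organise the catalyst complex and the two diene termini differ little in nucleophilicity. Endo selectivity may be incomplete.
- Fallback (known chemistry): a racemic cycloaddition carrying a covalently bound resolving group. It sets out from 3 and 2 and returns at 9.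
  - Semihydrogenation of 3 over Pd/CaCO3–Pb(OAc)2 gives (E)-3-methylpenta-2,4-dien-1-ol F1.
  - Acylation with (1S)-camphanic chloride and pyridine gives the dienyl camphanate F2.
  - F2 and 2 combine at 12–15 kbar in CH2Cl2 at rt without any acid to the endo adduct camphanate F3 and its diastereomer F4, which are separated by crystallisation or chromatography.
  - Hydrogenation of F3 over Pd/C gives the saturated camphanate F5.
  - NaOMe in MeOH releases 8, and PPTS in refluxing toluene converts it to 9.

**Step 6.**
- What may go wrong: the hydroxy dione may rest as the C5-bridged hemiketal and lose water only sluggishly. Alternatively the enol ether double bond may migrate under acid into conjugation with the C5 carbonyl.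
- Fallback: use the other internal closure instead of fighting it. It sets out from 7 and returns at 15 in the same number of steps.
  - CSA in MeOH converts 7, if the C5 mode is the thermodynamic one, to the bridged methyl ketal ketone F8 (C1–CH2–O–C5 with OMe on C5, C8 ketone free).
  - Wolff–Kishner reduction of F8 gives the bridged methyl ketal F9.
  - Aqueous acid opens F9 to the hydroxy ketone F10.
  - Swern oxidation and DBU epimerisation of F10 give 15.

**Step 5.**
- What may go wrong: poor facial selectivity, since the β face carries an axial angular methyl while the α face carries ring B and the C1 substituent. Pd-induced migration of the alkene to C1=C2 would erase C1.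

**Step 1.**
- What may go wrong: over-oxidation and aromatisation. The ene-dione tautomerises to 2,3-dimethylhydroquinone, which the oxidant converts to the quinone. Attack at the methyl C–H bonds may compete.
- Fallback: a stepwise γ-oxidation under non-radical conditions. It sets out from 1 and returns at 2.
  - Isopropenyl acetate and TsOH give 2,3-dimethylcyclohexa-1,3-dien-1-yl acetate F6.
  - Peracid oxidation (mCPBA, buffered) gives 4-hydroxy-2,3-dimethylcyclohex-2-en-1-one F7.
  - MnO2 in CH2Cl2 oxidises F7 to 2 under neutral conditions.

**Step 15.**
- What may go wrong: acetyl migration to the secondary oxygen or diacetylation, because the two hydroxyls of a monoacylglycerol differ only moderately and the product equilibrates under base.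
- Fallback: enzymatic transesterification of 23 with vinyl acetate and immobilised Candida antarctica lipase B in tert-butyl methyl ether, which acylates only the primary position at neutral pH. It sets out from 23, returns at 24, and makes no new compound.

## Further compounds

F1 | step 4 | (E)-3-methylpenta-2,4-dien-1-ol | C=C/C(C)=C/CO
F2 | step 4 | (E)-3-methylpenta-2,4-dien-1-yl (1S,4R)-camphanate | C=C/C(C)=C/COC(=O)[C@@]12CC[C@@](C)(C(=O)O1)C2(C)C
F3 | step 4 | endo adduct camphanate, decalin part (1R,4aS,8aR) | O=C(OC[C@@H]1C(C)=CC[C@]2(C)C(=O)CCC(=O)[C@]12C)[C@@]34CC[C@@](C)(C(=O)O3)C4(C)C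
F4 | step 4 | diastereomeric endo adduct camphanate, decalin part (1S,4aR,8aS) | O=C(OC[C@H]1C(C)=CC[C@@]2(C)C(=O)CCC(=O)[C@@]12C)[C@@]34CC[C@@](C)(C(=O)O3)C4(C)C
F5 | step 4 | saturated camphanate, decalin part as in 7 | O=C(OC[C@@H]1[C@H](C)CC[C@]2(C)C(=O)CCC(=O)[C@]12C)[C@@]34CC[C@@](C)(C(=O)O3)C4(C)C
F8 | step 6 | bridged methyl ketal ketone (C1–CH2–O–C5, OMe on C5, C8 ketone) | C[C@@H]1CC[C@]2(C)[C@@]3(OC)CCC(=O)[C@]2(C)[C@@H]1CO3
F9 | step 6 | bridged methyl ketal (C8 methylene) | C[C@@H]1CC[C@]2(C)[C@@]3(OC)CCC[C@]2(C)[C@@H]1CO3
F10 | step 6 | hydroxy ketone (C1–CH2OH α, C5 ketone, C8 methylene) | OC[C@@H]1[C@H](C)CC[C@]2(C)C(=O)CCC[C@]12C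
F6 | step 1 | 2,3-dimethylcyclohexa-1,3-dien-1-yl acetate | CC(=O)OC1=C(C)C(C)=CCC1
F7 | step 1 | 4-hydroxy-2,3-dimethylcyclohex-2-en-1-one (racemic) | CC1=C(C)C(=O)CCC1O
F0 | step 15 | none | none
A1 | alternative 1 | trienone: isopropenyl ketone with (R)-C2 methyl, tethered to the (Z)-diene C4a(Me)=C5(homoprenyl)–CH=CH2 | C=C(C)C(=O)[C@H](C)CC/C(C)=C(\C=C)CCC=C(C)C
A2 | alternative 1 | cis-fused octalone (C1 ketone) | O=C1[C@H](C)CC[C@]2(C)C(CCC=C(C)C)=CCC[C@]12C
A3 | alternative 2 | (2R)-6-ethyl-5-methyl-3,4-dihydro-2H-pyran carrying at C2 the (E)-tetrasubstituted alkenyl group | CCC1=C(C)CC[C@@H](O1)/C(CCC=C(C)C)=C(\C)CCO[Si](C)(C)C(C)(C)C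
A4 | alternative 2 | cyclohexenyl ethyl ketone | CCC(=O)[C@@]1(C)CCC=C(CCC=C(C)C)[C@@]1(C)CCO[Si](C)(C)C(C)(C)C
A5 | alternative 3 | ten-membered bridging lactone (O on C7, acyl chain from C4a) | O=C1C[C@H](C)CC[C@]2(C)[C@@H](O[Si](C)(C)C(C)(C)C)C[C@H](O1)C=C2C
A6 | alternative 3 | cis-fused octalin acid | OC(=O)[C@@H]1[C@H](C)CC[C@]2(C)[C@@H](O[Si](C)(C)C(C)(C)C)CC=C[C@]12C
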